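## Retrosynthetic overview

- The target, (2R,5R,9R,10R,13Z)-16-acetoxy-2-hydroxylabda-8(17),13-dien-15-oic acid, is unmasked by fluoride from its C2 silyl ether / C15 2-(trimethylsilyl)ethyl ester.
- Key disconnection C9–C10 (ring B): the exocyclic C8=C17 methylene is allylic to C9, and C9 is bonded to the methyl-bearing quaternary C10. This is the retron of an SE2′ attack by a C17-silylated C8=C9 alkene on a tertiary C10 cation of ring A. The axial C4 methyl (1,3 to C10) steers the attack so that the ring fusion becomes trans.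
- The monocyclic allylsilane is assembled by two successive Negishi couplings on a 1,1-dibromoalkene (C7–C8, then C8–C17), which unite a ring-A iodide with the complete C9–C16 side chain.
- Ring A comes from ketoisophorone: asymmetric transfer hydrogenation sets C2, enol triflate/vinylation adds C6–C7, and cyclic hydroboration sets C5–H and the C10 oxygen.
- Order of ring formation: ring A is present from the start; ring B is closed last, in step 15.

Key step: step 15

Assumption: the sense of induction in step 6 follows the usual aryl/alkenyl ketone model for the Noyori catalyst ((R,R)-ligand gives the (R)-carbinol); if it proves opposite, the (S,S)-catalyst is used.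

## Route

Step 1
Reactants: 1 tert-butyldimethyl(prop-2-yn-1-yloxy)silane
Product: 3 2-(trimethylsilyl)ethyl 4-[(tert-butyldimethylsilyl)oxy]but-2-ynoate, via lithium acetylide 2 (not isolated)
Conditions: n-BuLi, THF, −78 °C; then 4-nitrophenyl 2-(trimethylsilyl)ethyl carbonate, −78 → −20 °C; aq NH4Cl
Reagents that add atoms: 4-nitrophenyl 2-(trimethylsilyl)ethyl carbonate, C[Si](C)(C)CCOC(=O)Oc1ccc(cc1)[N+](=O)[O-]
Why: C-acylation of a lithium acetylide by a mixed carbonate, in which 4-nitrophenoxide is the better leaving group, should give the ynoate directly as its fluoride-labile ester.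

Step 2
Reactants: 3 2-(trimethylsilyl)ethyl 4-[(tert-butyldimethylsilyl)oxy]but-2-ynoate
Product: 5 2-(trimethylsilyl)ethyl (2Z)-3-{[(tert-butyldimethylsilyl)oxy]methyl}hepta-2,6-dienoate, via alkenylcopper adduct 4 (not isolated)
Conditions: but-3-enylmagnesium bromide, CuBr·SMe2, THF, −78 °C; aq NH4Cl at −78 °C
Reagents that add atoms: but-3-enylmagnesium bromide, C=CCC[Mg]Br
Why: syn carbocupration (organocopper conjugate addition) of the ynoate with cold protonation should place the butenyl group trans to the ester, so the CH2O group is cis to the ester as the 13Z geometry requires.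

Step 3
Reactants: 5 2-(trimethylsilyl)ethyl (2Z)-3-{[(tert-butyldimethylsilyl)oxy]methyl}hepta-2,6-dienoate
Product: 6 2-(trimethylsilyl)ethyl (2Z)-3-(acetoxymethyl)hepta-2,6-dienoate
Conditions: Ac2O, Cu(OTf)2 (5 mol %), CH2Cl2, 0 → 25 °C
Reagents that add atoms: acetic anhydride, CC(=O)OC(C)=O
Why: Lewis-acid-catalysed acylative cleavage of the silyl ether exchanges silicon for acetyl without freeing the γ-hydroxyl, which would lactonise onto the cis ester.

Step 4
Reactants: 6 2-(trimethylsilyl)ethyl (2Z)-3-(acetoxymethyl)hepta-2,6-dienoate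
Product: 8 2-(trimethylsilyl)ethyl (2Z)-3-(acetoxymethyl)-6-oxohex-2-enoate, via secondary ozonide 7 (not isolated)
Conditions: O3, CH2Cl2, −78 °C (Sudan Red 7B end point); then PPh3, −78 → 25 °C
Reagents that add atoms: ozone, [O-][O+]=O
Why: ozonolysis with reductive work-up should cleave only the electron-rich monosubstituted alkene, because the ester-conjugated trisubstituted alkene reacts far more slowly.

Step 5
Reactants: 8 2-(trimethylsilyl)ethyl (2Z)-3-(acetoxymethyl)-6-oxohex-2-enoate
Product: 9 2-(trimethylsilyl)ethyl (2Z)-3-(acetoxymethyl)-7,7-dibromohepta-2,6-dienoate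
Conditions: CBr4, PPh3, CH2Cl2, 0 °C
Reagents that add atoms: carbon tetrabromide, BrC(Br)(Br)Br
Why: Ramirez dibromo-olefination (first stage of the Corey–Fuchs sequence) converts the aldehyde into the 1,1-dibromoalkene under neutral conditions that the esters tolerate.

Step 6
Reactants: 10 ketoisophorone (2,6,6-trimethylcyclohex-2-ene-1,4-dione)
Product: 11 (4R)-4-hydroxy-2,6,6-trimethylcyclohex-2-en-1-one
Conditions: RuCl(p-cymene)[(R,R)-TsDPEN] (0.5 mol %), KOH (1 mol %), i-PrOH, 25 °C
Reagents that add atoms: none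
Why: Noyori asymmetric transfer hydrogenation should reduce only the unhindered enone carbonyl (the other is flanked by a quaternary carbon and the methyl-bearing alkene carbon) and set the C2 carbinol centre by catalyst control.

Step 7
Reactants: 11 (4R)-4-hydroxy-2,6,6-trimethylcyclohex-2-en-1-one
Product: 12 (4R)-4-[(tert-butyldimethylsilyl)oxy]-2,6,6-trimethylcyclohex-2-en-1-one
Conditions: TBSCl, imidazole, DMF, 25 °C
Reagents that add atoms: tert-butyldimethylsilyl chloride, CC(C)(C)[Si](C)(C)Cl
Why: standard silylation of a secondary alcohol; the stereocentre is not touched.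

Step 8
Reactants: 12 (4R)-4-[(tert-butyldimethylsilyl)oxy]-2,6,6-trimethylcyclohex-2-en-1-one
Product: 14 (4S)-4-[(tert-butyldimethylsilyl)oxy]-2,6,6-trimethylcyclohex-1-en-1-yl trifluoromethanesulfonate, via lithium enolate 13 (not isolated)
Conditions: LiBH(s-Bu)3, THF, −78 °C; then PhNTf2, −78 → 0 °C; aq NH4Cl
Reagents that add atoms: N-phenylbis(trifluoromethanesulfonimide), O=S(=O)(N(c1ccccc1)S(=O)(=O)C(F)(F)F)C(F)(F)F
Why: conjugate hydride reduction of the carbonyl-hindered enone should give the tetrasubstituted enolate regiospecifically, and O-sulfonylation traps it as the C5=C10 enol triflate (the descriptor changes only through priorities).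

Step 9
Reactants: 14 (4S)-4-[(tert-butyldimethylsilyl)oxy]-2,6,6-trimethylcyclohex-1-en-1-yl trifluoromethanesulfonate
Product: 15 tert-butyldimethyl{[(1S)-3,5,5-trimethyl-4-vinylcyclohex-3-en-1-yl]oxy}silane
Conditions: CH2=CHSnBu3, Pd(PPh3)4 (5 mol %), LiCl, THF, 65 °C
Reagents that add atoms: tributyl(vinyl)stannane, C=C[Sn](CCCC)(CCCC)CCCC
Why: Stille coupling of a hindered enol triflate with a vinylstannane (chloride-promoted) attaches C6 and C7 to C5.

Step 10
Reactants: 15 tert-butyldimethyl{[(1S)-3,5,5-trimethyl-4-vinylcyclohex-3-en-1-yl]oxy}silane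
Product: 17 (1R,2R,5R)-5-[(tert-butyldimethylsilyl)oxy]-2-(2-hydroxyethyl)-1,3,3-trimethylcyclohexan-1-ol, via cyclic borane 16 (not isolated)
Conditions: BH3·THF (2.5 equiv), THF, 0 → 45 °C; then aq NaOH, H2O2, 0 → 25 °C
Reagents that add atoms: hydrogen peroxide, OO
Why: cyclic hydroboration–oxidation of the 1,3-diene, in which boron first adds to the vinyl terminus (C7) and the tethered B–H then adds syn across C5=C10 with boron on C10, from the face anti to the pseudoaxial C4 methyl of the half-chair that keeps the silyloxy group equatorial, should set C5–H cis to the C2 oxygen, and oxidation proceeds with retention.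

Step 11
Reactants: 17 (1R,2R,5R)-5-[(tert-butyldimethylsilyl)oxy]-2-(2-hydroxyethyl)-1,3,3-trimethylcyclohexan-1-ol
Product: 18 (1R,2R,5R)-5-[(tert-butyldimethylsilyl)oxy]-2-(2-iodoethyl)-1,3,3-trimethylcyclohexan-1-ol
Conditions: I2, PPh3, imidazole, CH2Cl2, 0 °C
Reagents that add atoms: iodine, II
Why: Appel-type iodination is selective for the primary hydroxyl; the hindered tertiary alcohol should not react.

Step 12
Reactants: 18 (1R,2R,5R)-5-[(tert-butyldimethylsilyl)oxy]-2-(2-iodoethyl)-1,3,3-trimethylcyclohexan-1-ol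
Product: 19 (1R,2R,5R)-5-[(tert-butyldimethylsilyl)oxy]-2-(2-iodoethyl)-1,3,3-trimethylcyclohexyl acetate
Conditions: Ac2O, DMAP, Et3N, CH2Cl2, 25 °C
Reagents that add atoms: acetic anhydride, CC(=O)OC(C)=O
Why: DMAP-catalysed acylation turns the tertiary alcohol into a tertiary acetate, which protects it during organozinc formation and later serves as the ionisable leaving group at C10.

Step 13
Reactants: 19 (1R,2R,5R)-5-[(tert-butyldimethylsilyl)oxy]-2-(2-iodoethyl)-1,3,3-trimethylcyclohexyl acetate; 9 2-(trimethylsilyl)ethyl (2Z)-3-(acetoxymethyl)-7,7-dibromohepta-2,6-dienoate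
Product: 21 2-(trimethylsilyl)ethyl (2Z,6Z)-3-(acetoxymethyl)-9-{(1R,2R,4R)-2-acetoxy-4-[(tert-butyldimethylsilyl)oxy]-2,6,6-trimethylcyclohexyl}-7-bromonona-2,6-dienoate, via alkylzinc iodide 20 (not isolated)
Conditions: Zn, LiCl, THF, 40 °C; then 9, PdCl2(DPEphos) (5 mol %), THF, 0 → 25 °C
Reagents that add atoms: none
Why: zinc insertion into the primary iodide and trans-selective Negishi mono-alkylation of the 1,1-dibromoalkene should replace only the bromine trans to the C9 substituent, so C7 ends trans to C11 and the remaining bromine cis to it.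

Step 14
Reactants: 21 2-(trimethylsilyl)ethyl (2Z,6Z)-3-(acetoxymethyl)-9-{(1R,2R,4R)-2-acetoxy-4-[(tert-butyldimethylsilyl)oxy]-2,6,6-trimethylcyclohexyl}-7-bromonona-2,6-dienoate
Product: 22 2-(trimethylsilyl)ethyl (2Z,6Z)-3-(acetoxymethyl)-9-{(1R,2R,4R)-2-acetoxy-4-[(tert-butyldimethylsilyl)oxy]-2,6,6-trimethylcyclohexyl}-7-[(trimethylsilyl)methyl]nona-2,6-dienoate
Conditions: Me3SiCH2MgCl, ZnCl2, THF, 0 °C; then 21, Pd(P(t-Bu)3)2 (5 mol %), THF, 25 °C
Reagents that add atoms: (trimethylsilyl)methylmagnesium chloride, C[Si](C)(C)C[Mg]Cl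
Why: a second Negishi coupling with retention of alkene geometry (the bulky phosphine suppresses stereoisomerisation, and the silylmethyl group has no β-hydrogen) should give the allylsilane with CH2SiMe3 cis to C11.

Step 15
Reactants: 22 2-(trimethylsilyl)ethyl (2Z,6Z)-3-(acetoxymethyl)-9-{(1R,2R,4R)-2-acetoxy-4-[(tert-butyldimethylsilyl)oxy]-2,6,6-trimethylcyclohexyl}-7-[(trimethylsilyl)methyl]nona-2,6-dienoate
Product: 23 2-(trimethylsilyl)ethyl (2R,5R,9R,10R,13Z)-16-acetoxy-2-[(tert-butyldimethylsilyl)oxy]labda-8(17),13-dien-15-oate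
Conditions: SnCl4 (3 equiv), 2,6-di-tert-butyl-4-methylpyridine, CH2Cl2, −78 → −40 °C; aq NaHCO3
Reagents that add atoms: none
Why: SnCl4 ionises the tertiary C10 acetate to the tertiary C10 carbocation, C9 of the silylated C8=C9 alkene attacks C10, and the resulting β-silyl C8 cation loses the silyl group from C17 (SE2′) to leave the C8=C17 exocyclic alkene. The closest known reaction type is the allylsilane-terminated biomimetic cation–olefin cyclisation that gives exocyclic 8(17)-alkenes, an intramolecular Hosomi–Sakurai-type alkylation of a tertiary carbocation. Ring B closes in the 6-endo-trig mode (both C8 and C9 become ring atoms) through a chair-like transition state. C10 is set by ring A, whose chair keeps the C2 silyloxy group and the C5 tether equatorial: the axial C4 methyl blocks the axial trajectory, so C9 should enter equatorially and C20 become axial and trans to H5. C9 is set by the alkene geometry: C11 is trans to C7 and so sits equatorial in the chair, giving H9 cis to H5. The step needs chemoselective ionisation (only the tertiary acetate gives a stabilised cation, the primary allylic acetate and the esters do not), attack through C9 rather than C8 (secured by the β-silicon effect) and freedom from protodesilylation (secured by the hindered pyridine base).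

Step 16
Reactants: 23 2-(trimethylsilyl)ethyl (2R,5R,9R,10R,13Z)-16-acetoxy-2-[(tert-butyldimethylsilyl)oxy]labda-8(17),13-dien-15-oate
Product: 24 (2R,5R,9R,10R,13Z)-16-acetoxy-2-hydroxylabda-8(17),13-dien-15-oic acid
Conditions: TASF [(Me2N)3S+ Me3SiF2−] (4 equiv), DMF, 0 → 25 °C; pH 5 NaH2PO4 buffer
Reagents that add atoms: none
Why: fluoride-induced fragmentation of the 2-(trimethylsilyl)ethyl ester and cleavage of the secondary silyl ether under non-basic, anhydrous conditions should leave the primary acetate and the exocyclic alkene untouched, and mild acidification gives the free acid.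

## Compound list

1 | tert-butyldimethyl(prop-2-yn-1-yloxy)silane | C#CCO[Si](C)(C)C(C)(C)C | starting material
2 | lithium 3-[(tert-butyldimethylsilyl)oxy]prop-1-yn-1-ide | [Li]C#CCO[Si](C)(C)C(C)(C)C | intermediate
3 | 2-(trimethylsilyl)ethyl 4-[(tert-butyldimethylsilyl)oxy]but-2-ynoate | C[Si](C)(C)CCOC(=O)C#CCO[Si](C)(C)C(C)(C)C | intermediate
4 | alkenylcopper syn-adduct, 2-(trimethylsilyl)ethyl (2E)-3-{[(tert-butyldimethylsilyl)oxy]methyl}-2-cupriohepta-2,6-dienoate | C=CCC/C(=C(/C(=O)OCC[Si](C)(C)C)[Cu])CO[Si](C)(C)C(C)(C)C | intermediate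
5 | 2-(trimethylsilyl)ethyl (2Z)-3-{[(tert-butyldimethylsilyl)oxy]methyl}hepta-2,6-dienoate | C=CCC/C(=C/C(=O)OCC[Si](C)(C)C)CO[Si](C)(C)C(C)(C)C | intermediate
6 | 2-(trimethylsilyl)ethyl (2Z)-3-(acetoxymethyl)hepta-2,6-dienoate | C=CCC/C(=C/C(=O)OCC[Si](C)(C)C)COC(C)=O | intermediate
7 | secondary ozonide (1,2,4-trioxolane) of the terminal alkene of 6 | C1OOC(CC/C(=C/C(=O)OCC[Si](C)(C)C)COC(C)=O)O1 | intermediate
8 | 2-(trimethylsilyl)ethyl (2Z)-3-(acetoxymethyl)-6-oxohex-2-enoate | O=CCC/C(=C/C(=O)OCC[Si](C)(C)C)COC(C)=O | intermediate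
9 | 2-(trimethylsilyl)ethyl (2Z)-3-(acetoxymethyl)-7,7-dibromohepta-2,6-dienoate | BrC(Br)=CCC/C(=C/C(=O)OCC[Si](C)(C)C)COC(C)=O | intermediate
10 | ketoisophorone (2,6,6-trimethylcyclohex-2-ene-1,4-dione) | CC1=CC(=O)CC(C)(C)C1=O | starting material
11 | (4R)-4-hydroxy-2,6,6-trimethylcyclohex-2-en-1-one | O=C1C(C)(C)C[C@@H](O)C=C1C | intermediate
12 | (4R)-4-[(tert-butyldimethylsilyl)oxy]-2,6,6-trimethylcyclohex-2-en-1-one | O=C1C(C)(C)C[C@@H](O[Si](C)(C)C(C)(C)C)C=C1C | intermediate
13 | lithium (4S)-4-[(tert-butyldimethylsilyl)oxy]-2,6,6-trimethylcyclohex-1-en-1-olate | [Li]OC1=C(C)C[C@H](O[Si](C)(C)C(C)(C)C)CC1(C)C | intermediate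
14 | (4S)-4-[(tert-butyldimethylsilyl)oxy]-2,6,6-trimethylcyclohex-1-en-1-yl trifluoromethanesulfonate | O=S(=O)(OC1=C(C)C[C@H](O[Si](C)(C)C(C)(C)C)CC1(C)C)C(F)(F)F | intermediate
15 | tert-butyldimethyl{[(1S)-3,5,5-trimethyl-4-vinylcyclohex-3-en-1-yl]oxy}silane | C=CC1=C(C)C[C@H](O[Si](C)(C)C(C)(C)C)CC1(C)C | intermediate
16 | cyclic borane (B–H borolane bridging C7 and C10, trans-fused to ring A, H5 cis to boron) | B1CC[C@@H]2C(C)(C)C[C@@H](O[Si](C)(C)C(C)(C)C)C[C@@]12C | intermediate
17 | (1R,2R,5R)-5-[(tert-butyldimethylsilyl)oxy]-2-(2-hydroxyethyl)-1,3,3-trimethylcyclohexan-1-ol | OCC[C@@H]1C(C)(C)C[C@@H](O[Si](C)(C)C(C)(C)C)C[C@@]1(C)O | intermediate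
18 | (1R,2R,5R)-5-[(tert-butyldimethylsilyl)oxy]-2-(2-iodoethyl)-1,3,3-trimethylcyclohexan-1-ol | ICC[C@@H]1C(C)(C)C[C@@H](O[Si](C)(C)C(C)(C)C)C[C@@]1(C)O | intermediate
19 | (1R,2R,5R)-5-[(tert-butyldimethylsilyl)oxy]-2-(2-iodoethyl)-1,3,3-trimethylcyclohexyl acetate | ICC[C@@H]1C(C)(C)C[C@@H](O[Si](C)(C)C(C)(C)C)C[C@@]1(C)OC(C)=O | intermediate
20 | alkylzinc iodide derived from 19 (C7–ZnI) | I[Zn]CC[C@@H]1C(C)(C)C[C@@H](O[Si](C)(C)C(C)(C)C)C[C@@]1(C)OC(C)=O | intermediate
21 | 2-(trimethylsilyl)ethyl (2Z,6Z)-3-(acetoxymethyl)-9-{(1R,2R,4R)-2-acetoxy-4-[(tert-butyldimethylsilyl)oxy]-2,6,6-trimethylcyclohexyl}-7-bromonona-2,6-dienoate | Br/C(CC[C@@H]1C(C)(C)C[C@@H](O[Si](C)(C)C(C)(C)C)C[C@@]1(C)OC(C)=O)=C\CC/C(=C/C(=O)OCC[Si](C)(C)C)COC(C)=O | intermediate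
22 | 2-(trimethylsilyl)ethyl (2Z,6Z)-3-(acetoxymethyl)-9-{(1R,2R,4R)-2-acetoxy-4-[(tert-butyldimethylsilyl)oxy]-2,6,6-trimethylcyclohexyl}-7-[(trimethylsilyl)methyl]nona-2,6-dienoate | C[Si](C)(C)C/C(CC[C@@H]1C(C)(C)C[C@@H](O[Si](C)(C)C(C)(C)C)C[C@@]1(C)OC(C)=O)=C\CC/C(=C/C(=O)OCC[Si](C)(C)C)COC(C)=O | intermediate
23 | 2-(trimethylsilyl)ethyl (2R,5R,9R,10R,13Z)-16-acetoxy-2-[(tert-butyldimethylsilyl)oxy]labda-8(17),13-dien-15-oate | C=C1CC[C@@H]2C(C)(C)C[C@@H](O[Si](C)(C)C(C)(C)C)C[C@@]2(C)[C@@H]1CC/C(=C/C(=O)OCC[Si](C)(C)C)COC(C)=O | intermediate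
24 | (2R,5R,9R,10R,13Z)-16-acetoxy-2-hydroxylabda-8(17),13-dien-15-oic acid | C=C1CC[C@@H]2C(C)(C)C[C@@H](O)C[C@@]2(C)[C@@H]1CC/C(=C/C(=O)O)COC(C)=O | target

## Step count and risks

Total step count: 16. Longest linear sequence: 11 steps (steps 6–16, from ketoisophorone); the side-chain fragment (steps 1–5) joins at step 13.

Steps most likely to fail:

**Step 15 (ring-B closure).** The tertiary cation may lose a proton to ring alkenes faster than it is captured. The acid so released may protodesilylate the allylsilane. Attack along the axial trajectory would erode the trans ring fusion. The fallback sets out from 21 and returns at 23. It abandons the silane and uses the alkenyl bromide itself as the terminating group in a halo-olefin-terminated cationic cyclisation (SnCl4, CH2Cl2, −78 → 0 °C, then aqueous NaHCO3). Without a base, eliminated alkenes can re-enter by protonation. The α-bromo cation is hydrolysed on work-up to the C8 ketone F1, whose C9 centre is epimerisable and should settle with the side chain equatorial. Takai–Lombardo methylenation (Zn, CH2Br2, TiCl4, THF) then gives 23.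

**Step 10 (cyclic hydroboration).** The second B–H addition to the hindered tetrasubstituted ring alkene may be slow, so that the primary alkylborane is consumed by intermolecular addition to other vinyl groups. Facial selectivity may also be incomplete. The fallback sets out from 15 and returns at 17. Sensitised photo-oxygenation (O2, visible light, tetraphenylporphyrin, CH2Cl2, 0 °C) adds singlet oxygen across the diene in a [4+2] manner, anti to the pseudoaxial C4 methyl, to give the endoperoxide F2. Reduction of the O–O bond with thiourea in methanol gives the (Z)-enediol F3. Hydroxyl-directed hydrogenation with [Ir(cod)(PCy3)(py)]PF6 (H2, CH2Cl2) delivers hydrogen to C5 from the face of the C10 hydroxyl and gives 17.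

**Step 12 (tertiary acetate beside a primary iodide).** The hindered tertiary hydroxyl may displace the primary iodide four atoms away (five-membered ether formation) instead of being acylated, or the tertiary alcohol may eliminate. The fallback sets out from 17 and returns at 19. Both hydroxyls are acetylated (Ac2O, DMAP, Et3N, 40 °C) to the diacetate F4. The primary acetate alone is removed by methanolysis (K2CO3, MeOH, 0 °C) to give the hydroxy acetate F5. Appel iodination (I2, PPh3, imidazole) then gives 19, so the iodide and a free tertiary hydroxyl never coexist.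

Further compounds
F1 | step 15 | 2-(trimethylsilyl)ethyl (13Z)-16-acetoxy-2-[(tert-butyldimethylsilyl)oxy]-8-oxo-17-norlabd-13-en-15-oate (ring stereocentres as in 23) | O=C1CC[C@@H]2C(C)(C)C[C@@H](O[Si](C)(C)C(C)(C)C)C[C@@]2(C)[C@@H]1CC/C(=C/C(=O)OCC[Si](C)(C)C)COC(C)=O
F2 | step 10 | endoperoxide (3,6-dihydro-1,2-dioxine fused to ring A, O–O bridging C10 and C7, C5=C6 alkene) | O1OCC=C2C(C)(C)C[C@@H](O[Si](C)(C)C(C)(C)C)C[C@@]12C
F3 | step 10 | (Z)-enediol, (1R,5R)-5-[(tert-butyldimethylsilyl)oxy]-2-(2-hydroxyethylidene)-1,3,3-trimethylcyclohexan-1-ol | OC/C=C1/C(C)(C)C[C@@H](O[Si](C)(C)C(C)(C)C)C[C@@]1(C)O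
F4 | step 12 | (1R,2R,5R)-2-(2-acetoxyethyl)-5-[(tert-butyldimethylsilyl)oxy]-1,3,3-trimethylcyclohexyl acetate | CC(=O)OCC[C@@H]1C(C)(C)C[C@@H](O[Si](C)(C)C(C)(C)C)C[C@@]1(C)OC(C)=O
F5 | step 12 | (1R,2R,5R)-5-[(tert-butyldimethylsilyl)oxy]-2-(2-hydroxyethyl)-1,3,3-trimethylcyclohexyl acetate | OCC[C@@H]1C(C)(C)C[C@@H](O[Si](C)(C)C(C)(C)C)C[C@@]1(C)OC(C)=O
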